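**Strategy.** The route rests on reading C1(=O)–O2–C3–C4 of the lactone ring as a β-lactone into whose acyl–Cα bond (C1–C4) the aromatic edge C8a–C4a has been inserted. In the key step a 3,5-bis(benzyloxy)aryne undergoes σ-insertion into that bond of an enantiopure α-alkenyl β-lactone. One operation forms C4–C4a and C1–C8a, expands the oxetanone to the isochromanone, leaves C3 untouched and lets C4 settle thermodynamically, so both lactone epimers converge. The β-lactone comes from an alkaloid-catalysed ketene–glyoxylate [2+2] and a Horner–Wadsworth–Emmons olefination. The C5 hydroxyl is added last by Teuber oxidation and reduction.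

Key step: step 7

**Remarks on the chemistry (assumptions).**
- Isochromanone numbering is used throughout (C1 carbonyl, O2, C3, C4, C4a, C5–C8, C8a); Cα and Cβ are the side-chain alkene carbons on C4.
- The pseudoenantiomeric alkaloid catalyst in step 3 (O-trimethylsilylquinidine or O-trimethylsilylquinine) is taken as the one that gives the 2S lactone.
- Methyl glyoxylate, benzyl glyoxylate and 3,5-bis(benzyloxy)phenol are taken as commercial.

Step 1
Reactants: 1 trimethyl phosphonoacetate; 2 tert-butyl bromoacetate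
Product: 3 4-tert-butyl 1-methyl 2-(dimethoxyphosphoryl)butanedioate (racemic)
Conditions: NaH, THF, 0 °C to rt
Reagents that add atoms: none
Why: SN2 C-alkylation of the sodium phosphonoacetate carbanion by the α-bromo ester; the new stereocentre is irrelevant because step 4 turns it into an alkene carbon.

Step 2
Reactants: 3 4-tert-butyl 1-methyl 2-(dimethoxyphosphoryl)butanedioate
Product: 4 3-(dimethoxyphosphoryl)-4-methoxy-4-oxobutanoic acid
Conditions: CF3CO2H, CH2Cl2, rt
Reagents that add atoms: none
Why: Acidolysis of the tert-butyl ester (loss of isobutene) should leave the methyl ester and the phosphonate intact.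

Step 3
Reactants: 4 3-(dimethoxyphosphoryl)-4-methoxy-4-oxobutanoic acid; 5 methyl glyoxylate
Product: 8 methyl (2S)-3-[1-(dimethoxyphosphoryl)-2-methoxy-2-oxoethyl]-4-oxooxetane-2-carboxylate (isomers at C3 and at the side-chain carbon), via acyl chloride 6 (not isolated), via ketene 7 (not isolated)
Conditions: (COCl)2, cat. DMF, CH2Cl2, 0 °C; then slow addition to 5, O-trimethylsilylquinidine (10 mol %), LiClO4, iPr2NEt, CH2Cl2/Et2O, −78 °C
Reagents that add atoms: none
Why: Cinchona-alkaloid-catalysed acyl halide–aldehyde cyclocondensation (ketene–aldehyde [2+2] through the chiral ammonium enolate), in which the catalyst selects the aldehyde face and so sets C2 of the lactone (the later C3) as S; the two other centres are erased later.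

Step 4
Reactants: 8 methyl (2S)-3-[1-(dimethoxyphosphoryl)-2-methoxy-2-oxoethyl]-4-oxooxetane-2-carboxylate; 9 benzyl glyoxylate
Product: 10 methyl (2S)-3-[(1E)-3-(benzyloxy)-1-(methoxycarbonyl)-3-oxoprop-1-en-1-yl]-4-oxooxetane-2-carboxylate (both C3 epimers)
Conditions: LiCl, iPr2NEt, MeCN, 0 °C, short reaction time
Reagents that add atoms: none
Why: Horner–Wadsworth–Emmons olefination under Masamune–Roush conditions at the phosphonoacetate C–H (the most acidic site of 8) should give the trisubstituted E-alkene with the new ester trans to the methoxycarbonyl group, without touching C2.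

Step 5
Reactants: 11 3,5-bis(benzyloxy)phenol
Product: 12 3,5-bis(benzyloxy)-2-bromophenol
Conditions: NBS (1.0 equiv), CH2Cl2, −78 to 0 °C
Reagents that add atoms: N-bromosuccinimide, O=C1CCC(=O)N1Br
Why: Electrophilic aromatic bromination should go ortho to the free hydroxyl (para to one benzyloxy group) rather than into the more hindered position between the two benzyloxy groups.

Step 6
Reactants: 12 3,5-bis(benzyloxy)-2-bromophenol
Product: 15 3,5-bis(benzyloxy)-2-(trimethylsilyl)phenyl trifluoromethanesulfonate, via aryl silyl ether 13 (not isolated), via lithium silylphenolate 14 (not isolated)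
Conditions: (Me3Si)2NH, THF, reflux, then evaporation; n-BuLi, THF, −100 to −78 °C; Tf2O, −78 °C to rt
Reagents that add atoms: hexamethyldisilazane, C[Si](C)(C)N[Si](C)(C)C; trifluoromethanesulfonic anhydride, O=S(=O)(OS(=O)(=O)C(F)(F)F)C(F)(F)F
Why: O-Silylation, bromine–lithium exchange with 1,3-O→C silyl migration (retro-Brook rearrangement) and O-triflation give the ortho-silylaryl triflate used as aryne precursor.

Step 7
Reactants: 10 methyl (2S)-3-[(1E)-3-(benzyloxy)-1-(methoxycarbonyl)-3-oxoprop-1-en-1-yl]-4-oxooxetane-2-carboxylate; 15 3,5-bis(benzyloxy)-2-(trimethylsilyl)phenyl trifluoromethanesulfonate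
Product: 17 methyl (3S,4R)-6,8-bis(benzyloxy)-4-[(1E)-3-(benzyloxy)-1-(methoxycarbonyl)-3-oxoprop-1-en-1-yl]-1-oxo-3,4-dihydro-1H-isochromene-3-carboxylate, via 3,5-bis(benzyloxy)benzyne 16 (not isolated)
Conditions: KF, 18-crown-6, THF, 0 °C to rt, 15 (1.3 equiv) added slowly; AcOH quench at 0 °C
Reagents that add atoms: none
Why: Proposed new method: fluoride releases aryne 16 and, through the basic medium, the extended lactone enolate of 10; its lactone α-carbon (the later C4) adds to the aryne carbon remote from the flanking benzyloxy group, the resulting aryl anion attacks the strained lactone carbonyl (4-exo-trig), and the benzocyclobutenoxide fused to the oxetane cleaves its C1–C4 bond (Grob-type scission opening both four-membered rings) to a delocalised C4 carbanion that is protonated by the next molecule of 10. The closest known reaction type is the aryne acyl-alkylation (C–C σ-bond insertion) of β-keto esters and malonates, including the two-carbon ring expansion of cyclic β-keto esters; a β-lactone has not served as the acyl donor. The isochromanone ring is therefore not closed directly but arises by ring expansion of the oxetanone through the transient four-membered carbocycle. C3 is a spectator and stays S, whereas C4 is set by protonation of the planar enolate and equilibration through it to the more stable 3,4-trans (4R) isomer, so both C3 epimers of 10 and any Z-alkene should converge. The step needs (i) aryne regioselectivity, secured by the 3-benzyloxy group as in known acyl-alkylations of 3,5-dialkoxyarynes (acyl ortho to oxygen), (ii) attack through the lactone α-carbon and not the carbon next to the benzyl ester, expected because the ring-locked s-trans lactone is the stronger acceptor and vinylogous anions react α to the stronger acceptor, and (iii) C–C scission ahead of β-elimination of the enolates, favoured by strain release, low temperature and the nearly in-plane C–O bonds.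

Step 8
Reactants: 17 methyl (3S,4R)-6,8-bis(benzyloxy)-4-[(1E)-3-(benzyloxy)-1-(methoxycarbonyl)-3-oxoprop-1-en-1-yl]-1-oxo-3,4-dihydro-1H-isochromene-3-carboxylate
Product: 18 (2E)-3-[(3S,4R)-6,8-dihydroxy-3-(methoxycarbonyl)-1-oxo-3,4-dihydro-1H-isochromen-4-yl]-4-methoxy-4-oxobut-2-enoic acid
Conditions: BCl3, pentamethylbenzene, CH2Cl2, −78 °C; MeOH/H2O quench
Reagents that add atoms: none
Why: Lewis-acid debenzylation with a cation scavenger should cleave the two aryl benzyl ethers and the benzyl ester while the methyl esters, the lactone and the electron-poor alkene survive, since no base and no hydrogenation are involved.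

Step 9
Reactants: 18 (2E)-3-[(3S,4R)-6,8-dihydroxy-3-(methoxycarbonyl)-1-oxo-3,4-dihydro-1H-isochromen-4-yl]-4-methoxy-4-oxobut-2-enoic acid
Product: 20 (2E)-4-methoxy-4-oxo-3-[(3S,4R)-5,6,8-trihydroxy-3-(methoxycarbonyl)-1-oxo-3,4-dihydro-1H-isochromen-4-yl]but-2-enoic acid, via hydroxyquinone 19 (not isolated)
Conditions: (KSO3)2NO (2.2 equiv), KH2PO4 buffer (pH 6), H2O/acetone, 0 °C; then aqueous Na2S2O4, under argon
Reagents that add atoms: potassium nitrosodisulfonate (Fremy's salt), [K+].[K+].[O]N(S(=O)(=O)[O-])S(=O)(=O)[O-]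
Why: Teuber oxidation should turn the C8 phenol into the para-quinone at C5 (its only free para position, also ortho to the C6 hydroxyl), and dithionite should reduce the 6-hydroxy-5,8-quinone to the 5,6,8-trihydroxyarene without touching C3 or C4.

**Compound list**

1 | trimethyl phosphonoacetate | COC(=O)CP(=O)(OC)OC | starting material
2 | tert-butyl bromoacetate | CC(C)(C)OC(=O)CBr | starting material
3 | 4-tert-butyl 1-methyl 2-(dimethoxyphosphoryl)butanedioate | COC(=O)C(CC(=O)OC(C)(C)C)P(=O)(OC)OC | intermediate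
4 | 3-(dimethoxyphosphoryl)-4-methoxy-4-oxobutanoic acid | COC(=O)C(CC(=O)O)P(=O)(OC)OC | intermediate
5 | methyl glyoxylate | COC(=O)C=O | starting material
6 | methyl 4-chloro-2-(dimethoxyphosphoryl)-4-oxobutanoate | COC(=O)C(CC(=O)Cl)P(=O)(OC)OC | intermediate
7 | methyl 2-(dimethoxyphosphoryl)-4-oxobut-3-enoate (ketene) | COC(=O)C(C=C=O)P(=O)(OC)OC | intermediate
8 | methyl (2S)-3-[1-(dimethoxyphosphoryl)-2-methoxy-2-oxoethyl]-4-oxooxetane-2-carboxylate | COC(=O)C(P(=O)(OC)OC)C1C(=O)O[C@@H]1C(=O)OC | intermediate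
9 | benzyl glyoxylate | O=CC(=O)OCc1ccccc1 | starting material
10 | methyl (2S)-3-[(1E)-3-(benzyloxy)-1-(methoxycarbonyl)-3-oxoprop-1-en-1-yl]-4-oxooxetane-2-carboxylate | COC(=O)/C(=C/C(=O)OCc1ccccc1)C1C(=O)O[C@@H]1C(=O)OC | intermediate
11 | 3,5-bis(benzyloxy)phenol | Oc1cc(OCc2ccccc2)cc(OCc2ccccc2)c1 | starting material
12 | 3,5-bis(benzyloxy)-2-bromophenol | Oc1cc(OCc2ccccc2)cc(OCc2ccccc2)c1Br | intermediate
13 | [3,5-bis(benzyloxy)-2-bromophenoxy]trimethylsilane | C[Si](C)(C)Oc1cc(OCc2ccccc2)cc(OCc2ccccc2)c1Br | intermediate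
14 | lithium 3,5-bis(benzyloxy)-2-(trimethylsilyl)phenolate | [Li+].[O-]c1cc(OCc2ccccc2)cc(OCc2ccccc2)c1[Si](C)(C)C | intermediate
15 | 3,5-bis(benzyloxy)-2-(trimethylsilyl)phenyl trifluoromethanesulfonate | C[Si](C)(C)c1c(OCc2ccccc2)cc(OCc2ccccc2)cc1OS(=O)(=O)C(F)(F)F | intermediate
16 | 3,5-bis(benzyloxy)benzyne | C1#CC(OCc2ccccc2)=CC(OCc2ccccc2)=C1 | intermediate
17 | methyl (3S,4R)-6,8-bis(benzyloxy)-4-[(1E)-3-(benzyloxy)-1-(methoxycarbonyl)-3-oxoprop-1-en-1-yl]-1-oxo-3,4-dihydro-1H-isochromene-3-carboxylate | COC(=O)/C(=C/C(=O)OCc1ccccc1)[C@H]1c2cc(OCc3ccccc3)cc(OCc3ccccc3)c2C(=O)O[C@@H]1C(=O)OC | intermediate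
18 | (2E)-3-[(3S,4R)-6,8-dihydroxy-3-(methoxycarbonyl)-1-oxo-3,4-dihydro-1H-isochromen-4-yl]-4-methoxy-4-oxobut-2-enoic acid | COC(=O)/C(=C/C(=O)O)[C@H]1c2cc(O)cc(O)c2C(=O)O[C@@H]1C(=O)OC | intermediate
19 | (2E)-3-[(3S,4R)-6-hydroxy-3-(methoxycarbonyl)-1,5,8-trioxo-3,4,5,8-tetrahydro-1H-isochromen-4-yl]-4-methoxy-4-oxobut-2-enoic acid | COC(=O)/C(=C/C(=O)O)[C@H]1C2=C(C(=O)O[C@@H]1C(=O)OC)C(=O)C=C(O)C2=O | intermediate
20 | (2E)-4-methoxy-4-oxo-3-[(3S,4R)-5,6,8-trihydroxy-3-(methoxycarbonyl)-1-oxo-3,4-dihydro-1H-isochromen-4-yl]but-2-enoic acid | COC(=O)/C(=C/C(=O)O)[C@H]1c2c(O)c(O)cc(O)c2C(=O)O[C@@H]1C(=O)OC | target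

**Step count.** Total: 9 steps. Longest linear sequence: 7 steps (1, 2, 3, 4, 7, 8, 9); steps 5 and 6 form the aryne branch.

**Steps most likely to fail**

1. Step 7 (Proposed new method). The ambident extended enolate may attack the aryne through the carbon next to the benzyl ester instead of the lactone α-carbon, or the lactone enolates (of 10 or of 17) may ring-open by β-elimination before protonation. Fallback with known chemistry, changing from ring expansion to acyclic insertion with later lactone construction and resolution; it sets out from 15 and comes back at 18. Fluoride-induced aryne formation from 15 in the presence of commercial trimethyl (E)-aconitate (malonate-type C–C insertion through its symmetric allyl anion) should give methyl 2,4-bis(benzyloxy)-6-[(2E)-2,3-bis(methoxycarbonyl)prop-2-en-1-yl]benzoate F1. Saponification of the least hindered ester on the CH= carbon with one equivalent of LiOH should give the monoacid F2. Lateral deprotonation (LDA, 2.2 equiv, −78 °C) and addition of 5, with lactonisation of the aldolate onto the aryl ester, should give the racemic trans lactone acid F3. Resolution as the 1-phenylethylammonium salt (enantiopure amine, whichever antipode selects the isomer drawn) should give the (3S,4R) acid F4, and BCl3/pentamethylbenzene returns to 18.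

2. Step 4. The amine/LiCl medium may deprotonate the acidic product and open the β-lactone, and the E selectivity may erode. Fallback, olefinating before the lactone is made; it sets out from 3 and comes back at 10. Olefination of 3 with 9 (LiCl, DBU) should give 1-benzyl 2-methyl 3-tert-butyl (1E)-prop-1-ene-1,2,3-tricarboxylate F5; CF3CO2H the acid (3E)-5-(benzyloxy)-3-(methoxycarbonyl)-5-oxopent-3-enoic acid F6; (COCl)2 the acyl chloride F7. Dehydrochlorination to the vinylketene F8 in the presence of 5 under the conditions of step 3 should give 10 directly; the risk of that variant is a competing [4+2] mode of the vinylketene.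

3. Step 9. The acyl-deactivated phenol may oxidise slowly, and the quinone may tautomerise through its acidic C4–H (quinone methide), which would scramble C4 or dehydrogenate C3–C4. Fallback, introducing the oxygen before deprotection by halogenation, borylation and oxidation; it sets out from 17 and comes back at 20. NBS (MeCN, 0 °C) should brominate C5 (para to the C8 ether, ortho to the C6 ether) to the 5-bromo compound F9; Miyaura borylation (B2pin2, Pd(dppf)Cl2, KOAc, dioxane) should give the 5-pinacolboronate F10; NaBO3·4H2O (THF/H2O) the 5-hydroxy compound F11; BCl3/pentamethylbenzene then removes the three benzyl groups and gives 20.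

Further compounds
F1 | step 7 | methyl 2,4-bis(benzyloxy)-6-[(2E)-2,3-bis(methoxycarbonyl)prop-2-en-1-yl]benzoate | COC(=O)/C(=C/C(=O)OC)Cc1cc(OCc2ccccc2)cc(OCc2ccccc2)c1C(=O)OC
F2 | step 7 | (2E)-3-{[3,5-bis(benzyloxy)-2-(methoxycarbonyl)phenyl]methyl}-4-methoxy-4-oxobut-2-enoic acid | COC(=O)/C(=C/C(=O)O)Cc1cc(OCc2ccccc2)cc(OCc2ccccc2)c1C(=O)OC
F3 | step 7 | racemic trans (2E)-3-[6,8-bis(benzyloxy)-3-(methoxycarbonyl)-1-oxo-3,4-dihydro-1H-isochromen-4-yl]-4-methoxy-4-oxobut-2-enoic acid | COC(=O)/C(=C/C(=O)O)C1c2cc(OCc3ccccc3)cc(OCc3ccccc3)c2C(=O)OC1C(=O)OC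
F4 | step 7 | (2E)-3-[(3S,4R)-6,8-bis(benzyloxy)-3-(methoxycarbonyl)-1-oxo-3,4-dihydro-1H-isochromen-4-yl]-4-methoxy-4-oxobut-2-enoic acid | COC(=O)/C(=C/C(=O)O)[C@H]1c2cc(OCc3ccccc3)cc(OCc3ccccc3)c2C(=O)O[C@@H]1C(=O)OC
F5 | step 4 | 1-benzyl 2-methyl 3-tert-butyl (1E)-prop-1-ene-1,2,3-tricarboxylate | COC(=O)/C(=C/C(=O)OCc1ccccc1)CC(=O)OC(C)(C)C
F6 | step 4 | (3E)-5-(benzyloxy)-3-(methoxycarbonyl)-5-oxopent-3-enoic acid | COC(=O)/C(=C/C(=O)OCc1ccccc1)CC(=O)O
F7 | step 4 | 1-benzyl 2-methyl (1E)-4-chloro-4-oxobut-1-ene-1,2-dicarboxylate | COC(=O)/C(=C/C(=O)OCc1ccccc1)CC(=O)Cl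
F8 | step 4 | 1-benzyl 2-methyl (1E)-4-oxobuta-1,3-diene-1,2-dicarboxylate (vinylketene) | COC(=O)/C(=C/C(=O)OCc1ccccc1)C=C=O
F9 | step 9 | methyl (3S,4S)-6,8-bis(benzyloxy)-4-[(1E)-3-(benzyloxy)-1-(methoxycarbonyl)-3-oxoprop-1-en-1-yl]-5-bromo-1-oxo-3,4-dihydro-1H-isochromene-3-carboxylate | COC(=O)/C(=C/C(=O)OCc1ccccc1)[C@H]1c2c(Br)c(OCc3ccccc3)cc(OCc3ccccc3)c2C(=O)O[C@@H]1C(=O)OC
F10 | step 9 | methyl (3S,4R)-6,8-bis(benzyloxy)-4-[(1E)-3-(benzyloxy)-1-(methoxycarbonyl)-3-oxoprop-1-en-1-yl]-1-oxo-5-(4,4,5,5-tetramethyl-1,3,2-dioxaborolan-2-yl)-3,4-dihydro-1H-isochromene-3-carboxylate | COC(=O)/C(=C/C(=O)OCc1ccccc1)[C@H]1c2c(B3OC(C)(C)C(C)(C)O3)c(OCc3ccccc3)cc(OCc3ccccc3)c2C(=O)O[C@@H]1C(=O)OC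
F11 | step 9 | methyl (3S,4R)-6,8-bis(benzyloxy)-4-[(1E)-3-(benzyloxy)-1-(methoxycarbonyl)-3-oxoprop-1-en-1-yl]-5-hydroxy-1-oxo-3,4-dihydro-1H-isochromene-3-carboxylate | COC(=O)/C(=C/C(=O)OCc1ccccc1)[C@H]1c2c(O)c(OCc3ccccc3)cc(OCc3ccccc3)c2C(=O)O[C@@H]1C(=O)OC
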